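**Retrosynthetic overview**
- The target comes from global MOM removal of a penta-MOM bis-ketone. Both 2,4-dioxygenated aryl ketones are made at once by adding one aryllithium to a bis-Weinreb amide, and the E-enone arm comes from a Wittig reaction on a C5 aldehyde.
- Only the dihydrofuran ring is built (the three benzene rings are bought). It is closed at O1–C7a by intramolecular SNAr of the C2 alkoxide on an aryl fluoride para to CHO.
- The C2–C3 bond is formed in a Wolff rearrangement (a [1,2]-sigmatropic shift with retention) of an α-aryl-α-diazoketone. The aryl group is put on the diazoketone by Pd-catalysed C–H arylation with 4-fluoro-3-iodobenzaldehyde.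
- C2 is bought in (S)-4-hydroxymandelic acid and its C–O bond is never broken. C3, which is α to a carbonyl, is equilibrated trans to it.

Assumption: (S)-4-hydroxymandelic acid is taken as a purchasable single enantiomer (the natural L-acid; the racemate is an industrial intermediate).

**Route**

Step 1
Reactants: 1 (S)-4-hydroxymandelic acid
Product: 3 (2S)-2-hydroxy-2-[4-(methoxymethoxy)phenyl]acetic acid, via MOM ester 2 (not isolated)
Conditions: MOMCl (2.2 equiv), i-Pr2NEt, CH2Cl2–DMF, 0 °C → rt; then NaOH (1 M aq), THF, 0 °C; HCl to pH 4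
Reagents that add atoms: chloromethyl methyl ether (MOMCl), COCCl; sodium hydroxide NaOH (its oxygen ends in the CO2H group), [Na+].[OH-]
Why: MOM alkylation takes the phenol and the acid but not the slower secondary alcohol, and the acylal-type MOM ester is then saponified cold within minutes, so the benzylic stereocentre is not touched (MOM protection, ester hydrolysis).

Step 2
Reactants: 3 (2S)-2-hydroxy-2-[4-(methoxymethoxy)phenyl]acetic acid
Product: 4 tert-butyldimethylsilyl (2S)-2-(tert-butyldimethylsilyloxy)-2-[4-(methoxymethoxy)phenyl]acetate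
Conditions: TBSCl (2.5 equiv), imidazole, DMF, rt
Reagents that add atoms: tert-butyldimethylsilyl chloride (TBSCl), CC(C)(C)[Si](C)(C)Cl
Why: Imidazole-promoted silylation caps the secondary alcohol and turns the acid into a silyl ester in one operation, which sets up acid chloride formation under neutral conditions.

Step 3
Reactants: 4 tert-butyldimethylsilyl (2S)-2-(tert-butyldimethylsilyloxy)-2-[4-(methoxymethoxy)phenyl]acetate
Product: 6 (3S)-3-(tert-butyldimethylsilyloxy)-1-diazo-3-[4-(methoxymethoxy)phenyl]propan-2-one, via acid chloride 5 (not isolated)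
Conditions: (COCl)2, DMF (cat.), CH2Cl2, 0 °C → rt; evaporate; CH2N2 (3 equiv), Et2O, 0 °C
Reagents that add atoms: diazomethane, C=[N+]=[N-]
Why: Oxalyl chloride/DMF converts a silyl ester into the acid chloride without free HCl or base, so the α-silyloxy benzylic centre does not racemise, and excess diazomethane is acylated to the α-diazoketone (first half of an Arndt–Eistert sequence).

Step 4
Reactants: 6 (3S)-3-(tert-butyldimethylsilyloxy)-1-diazo-3-[4-(methoxymethoxy)phenyl]propan-2-one; 7 4-fluoro-3-iodobenzaldehyde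
Product: 8 (3S)-3-(tert-butyldimethylsilyloxy)-1-diazo-1-(2-fluoro-5-formylphenyl)-3-[4-(methoxymethoxy)phenyl]propan-2-one
Conditions: Pd(PPh3)4 (5 mol%), Ag2CO3 (0.6 equiv), Et3N, PhMe, rt
Reagents that add atoms: none
Why: Pd-catalysed C–H arylation of an acyldiazomethane with an aryl iodide keeps the diazo group and runs at room temperature with weak base, so C2 stays intact and the aldehyde and aryl fluoride are spectators (cross-coupling).

Step 5
Reactants: 8 (3S)-3-(tert-butyldimethylsilyloxy)-1-diazo-1-(2-fluoro-5-formylphenyl)-3-[4-(methoxymethoxy)phenyl]propan-2-one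
Product: 10 (3R)-3-(tert-butyldimethylsilyloxy)-2-(2-fluoro-5-formylphenyl)-N-methoxy-N-methyl-3-[4-(methoxymethoxy)phenyl]propanamide as a mixture of C2 epimers, via aryl ketene 9 (not isolated)
Conditions: hν (450 nm LEDs), PhMe, rt; then MeNH(OMe) (2 equiv), 0 °C
Reagents that add atoms: N,O-dimethylhydroxylamine, CNOC
Why: In the Wolff rearrangement the silyloxybenzyl carbon migrates from the carbonyl carbon to the diazo carbon as N2 leaves, a concerted suprafacial [1,2]-sigmatropic shift that forms the C2–C3 bond with retention at the bought stereocentre, and the aryl ketene is trapped by the amine (the new α-centre forms as an epimer mixture and is corrected later).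

Step 6
Reactants: 10 (3R)-3-(tert-butyldimethylsilyloxy)-2-(2-fluoro-5-formylphenyl)-N-methoxy-N-methyl-3-[4-(methoxymethoxy)phenyl]propanamide
Product: 12 (2R,3R)-5-formyl-N-methoxy-N-methyl-2-[4-(methoxymethoxy)phenyl]-2,3-dihydro-1-benzofuran-3-carboxamide, via alkoxide 11 (not isolated)
Conditions: TBAF (1.5 equiv), THF, 0 °C → rt
Reagents that add atoms: none
Why: Fluoride desilylation frees the alkoxide, which closes the five-membered ring by intramolecular SNAr on the fluoride para to the formyl group without breaking the C2–O bond (retention at C2), and the basic medium equilibrates the acidic C3–H towards the trans isomer dictated by C2 (any cis material converges in step 10).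

Step 7
Reactants: 12 (2R,3R)-5-formyl-N-methoxy-N-methyl-2-[4-(methoxymethoxy)phenyl]-2,3-dihydro-1-benzofuran-3-carboxamide; 13 N-methoxy-N-methyl-2-(triphenylphosphoranylidene)acetamide
Product: 14 (2R,3R)-N-methoxy-5-{(1E)-3-[methoxy(methyl)amino]-3-oxoprop-1-en-1-yl}-N-methyl-2-[4-(methoxymethoxy)phenyl]-2,3-dihydro-1-benzofuran-3-carboxamide
Conditions: PhMe, 80 °C
Reagents that add atoms: none
Why: Wittig olefination with a stabilised, non-basic phosphorane gives the E-alkene selectively and leaves the base-sensitive β-aryloxy amide and both stereocentres alone.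

Step 8
Reactants: 15 4-bromoresorcinol
Product: 16 1-bromo-2,4-bis(methoxymethoxy)benzene
Conditions: MOMCl (2.5 equiv), i-Pr2NEt, CH2Cl2, 0 °C → rt
Reagents that add atoms: chloromethyl methyl ether (MOMCl), COCCl
Why: Standard MOM protection of both phenols makes the bromide fit for bromine–lithium exchange.

Step 9
Reactants: 14 (2R,3R)-N-methoxy-5-{(1E)-3-[methoxy(methyl)amino]-3-oxoprop-1-en-1-yl}-N-methyl-2-[4-(methoxymethoxy)phenyl]-2,3-dihydro-1-benzofuran-3-carboxamide; 16 1-bromo-2,4-bis(methoxymethoxy)benzene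
Product: 18 (2E)-1-[2,4-bis(methoxymethoxy)phenyl]-3-{(2R,3R)-3-[2,4-bis(methoxymethoxy)benzoyl]-2-[4-(methoxymethoxy)phenyl]-2,3-dihydro-1-benzofuran-5-yl}prop-2-en-1-one, via aryllithium 17 (not isolated)
Conditions: 16 (3 equiv), n-BuLi, THF, −78 °C; then 14, −78 °C; sat. aq NH4Cl
Reagents that add atoms: none
Why: Bromine–lithium exchange gives the aryllithium, which adds once to each Weinreb amide (chelated tetrahedral intermediates, 1,2-addition at the unsaturated amide), so both aryl ketones appear on work-up while the low temperature suppresses C3 enolisation and keeps the trans relationship.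

Step 10
Reactants: 18 (2E)-1-[2,4-bis(methoxymethoxy)phenyl]-3-{(2R,3R)-3-[2,4-bis(methoxymethoxy)benzoyl]-2-[4-(methoxymethoxy)phenyl]-2,3-dihydro-1-benzofuran-5-yl}prop-2-en-1-one
Product: 19 (2E)-1-(2,4-dihydroxyphenyl)-3-[(2R,3R)-3-(2,4-dihydroxybenzoyl)-2-(4-hydroxyphenyl)-2,3-dihydro-1-benzofuran-5-yl]prop-2-en-1-one (target)
Conditions: HCl (3 M aq), MeOH–THF, 45 °C
Reagents that add atoms: none
Why: Acid-catalysed acetal exchange with methanol removes all five MOM groups, and under the same conditions C3, now α to an aryl ketone, stays in or returns to the thermodynamically preferred trans arrangement relative to C2.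

**Compound list**
1 | (S)-4-hydroxymandelic acid, (2S)-2-hydroxy-2-(4-hydroxyphenyl)acetic acid | O[C@@H](c1ccc(O)cc1)C(=O)O | starting material
2 | methoxymethyl (2S)-2-hydroxy-2-[4-(methoxymethoxy)phenyl]acetate | O[C@@H](c1ccc(OCOC)cc1)C(=O)OCOC | intermediate (not isolated)
3 | (2S)-2-hydroxy-2-[4-(methoxymethoxy)phenyl]acetic acid | O[C@@H](c1ccc(OCOC)cc1)C(=O)O | intermediate
4 | tert-butyldimethylsilyl (2S)-2-(tert-butyldimethylsilyloxy)-2-[4-(methoxymethoxy)phenyl]acetate | CC(C)(C)[Si](C)(C)O[C@@H](c1ccc(OCOC)cc1)C(=O)O[Si](C)(C)C(C)(C)C | intermediate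
5 | (2S)-2-(tert-butyldimethylsilyloxy)-2-[4-(methoxymethoxy)phenyl]acetyl chloride | CC(C)(C)[Si](C)(C)O[C@@H](c1ccc(OCOC)cc1)C(Cl)=O | intermediate (not isolated)
6 | (3S)-3-(tert-butyldimethylsilyloxy)-1-diazo-3-[4-(methoxymethoxy)phenyl]propan-2-one | CC(C)(C)[Si](C)(C)O[C@@H](c1ccc(OCOC)cc1)C(=O)C=[N+]=[N-] | intermediate
7 | 4-fluoro-3-iodobenzaldehyde | O=Cc1ccc(F)c(I)c1 | starting material
8 | (3S)-3-(tert-butyldimethylsilyloxy)-1-diazo-1-(2-fluoro-5-formylphenyl)-3-[4-(methoxymethoxy)phenyl]propan-2-one | CC(C)(C)[Si](C)(C)O[C@@H](c1ccc(OCOC)cc1)C(=O)C(=[N+]=[N-])c1cc(C=O)ccc1F | intermediate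
9 | (3S)-3-(tert-butyldimethylsilyloxy)-2-(2-fluoro-5-formylphenyl)-3-[4-(methoxymethoxy)phenyl]prop-1-en-1-one (aryl ketene) | CC(C)(C)[Si](C)(C)O[C@@H](c1ccc(OCOC)cc1)C(=C=O)c1cc(C=O)ccc1F | intermediate (not isolated)
10 | (3R)-3-(tert-butyldimethylsilyloxy)-2-(2-fluoro-5-formylphenyl)-N-methoxy-N-methyl-3-[4-(methoxymethoxy)phenyl]propanamide, both C2 epimers | CC(C)(C)[Si](C)(C)O[C@@H](c1ccc(OCOC)cc1)C(C(=O)N(C)OC)c1cc(C=O)ccc1F | intermediate
11 | (3R)-2-(2-fluoro-5-formylphenyl)-3-hydroxy-N-methoxy-N-methyl-3-[4-(methoxymethoxy)phenyl]propanamide, formed as its tetrabutylammonium alkoxide | O[C@@H](c1ccc(OCOC)cc1)C(C(=O)N(C)OC)c1cc(C=O)ccc1F | intermediate (not isolated)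
12 | (2R,3R)-5-formyl-N-methoxy-N-methyl-2-[4-(methoxymethoxy)phenyl]-2,3-dihydro-1-benzofuran-3-carboxamide (trans) | O=Cc1ccc2c(c1)[C@@H](C(=O)N(C)OC)[C@H](c1ccc(OCOC)cc1)O2 | intermediate
13 | N-methoxy-N-methyl-2-(triphenylphosphoranylidene)acetamide | CON(C)C(=O)C=P(c1ccccc1)(c1ccccc1)c1ccccc1 | starting material
14 | (2R,3R)-N-methoxy-5-{(1E)-3-[methoxy(methyl)amino]-3-oxoprop-1-en-1-yl}-N-methyl-2-[4-(methoxymethoxy)phenyl]-2,3-dihydro-1-benzofuran-3-carboxamide | CON(C)C(=O)/C=C/c1ccc2c(c1)[C@@H](C(=O)N(C)OC)[C@H](c1ccc(OCOC)cc1)O2 | intermediate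
15 | 4-bromoresorcinol (4-bromobenzene-1,3-diol) | Oc1ccc(Br)c(O)c1 | starting material
16 | 1-bromo-2,4-bis(methoxymethoxy)benzene | COCOc1ccc(Br)c(OCOC)c1 | intermediate
17 | [2,4-bis(methoxymethoxy)phenyl]lithium | [Li]c1ccc(OCOC)cc1OCOC | intermediate (not isolated)
18 | (2E)-1-[2,4-bis(methoxymethoxy)phenyl]-3-{(2R,3R)-3-[2,4-bis(methoxymethoxy)benzoyl]-2-[4-(methoxymethoxy)phenyl]-2,3-dihydro-1-benzofuran-5-yl}prop-2-en-1-one | O=C(/C=C/c1ccc2c(c1)[C@@H](C(=O)c1ccc(OCOC)cc1OCOC)[C@H](c1ccc(OCOC)cc1)O2)c1ccc(OCOC)cc1OCOC | intermediate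
19 | (2E)-1-(2,4-dihydroxyphenyl)-3-[(2R,3R)-3-(2,4-dihydroxybenzoyl)-2-(4-hydroxyphenyl)-2,3-dihydro-1-benzofuran-5-yl]prop-2-en-1-one | O=C(/C=C/c1ccc2c(c1)[C@@H](C(=O)c1ccc(O)cc1O)[C@H](c1ccc(O)cc1)O2)c1ccc(O)cc1O | target

**Step count**
Total steps: 10. Longest linear sequence: 9 (steps 1–7, 9, 10); step 8 is a one-step side branch.

**Steps most likely to fail, with fallbacks**

Step 4 (Pd C–H arylation of the diazoketone). The coupling may be slow with the hindered ortho-fluoro iodide, or the diazo group may be lost. The fallback sets out from 6 (and uses 7) and comes back at 8. One equivalent of HBr in Et2O at −78 °C converts 6 into the bromomethyl ketone (3S)-1-bromo-3-(tert-butyldimethylsilyloxy)-3-[4-(methoxymethoxy)phenyl]propan-2-one F1. Zn dust with LiCl in THF converts 7 into (2-fluoro-5-formylphenyl)zinc iodide F2, which tolerates its own aldehyde. Negishi coupling of F1 with F2 (Pd(PPh3)4 cat., THF, rt) gives the benzyl ketone (1S)-1-(tert-butyldimethylsilyloxy)-3-(2-fluoro-5-formylphenyl)-1-[4-(methoxymethoxy)phenyl]propan-2-one F3. Regitz diazo transfer (p-acetamidobenzenesulfonyl azide, DBU, MeCN, 0 °C) onto the doubly activated CH2, which is far more acidic than the silyloxy-bearing CH, returns to 8.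

Step 6 (desilylation and SNAr). The free β-alkoxide of an α-aryl amide can undergo retro-aldol cleavage, or the β-oxygen can be eliminated, before the ring closes. The fallback sets out from 8 and comes back at 12. The Wolff rearrangement of step 5 is run in THF–H2O so that ketene 9 is trapped by water as (3R)-3-(tert-butyldimethylsilyloxy)-2-(2-fluoro-5-formylphenyl)-3-[4-(methoxymethoxy)phenyl]propanoic acid F4. TBAF then generates a carboxylate–alkoxide dianion, in which retro-aldol and elimination are shut down, and SNAr closure gives (2R,3R)-5-formyl-2-[4-(methoxymethoxy)phenyl]-2,3-dihydro-1-benzofuran-3-carboxylic acid F5. Carbodiimide coupling (EDC, HOBt) with MeNH(OMe) returns to 12.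

Step 9 (double aryllithium addition). The aryllithium can deprotonate the acidic C3–H instead of adding, leaving the C3 amide untouched. The fallback sets out from 14 and comes back at 18. i-Bu2AlH at −78 °C reduces both Weinreb amides to the dialdehyde (2R,3R)-2-[4-(methoxymethoxy)phenyl]-5-[(1E)-3-oxoprop-1-en-1-yl]-2,3-dihydro-1-benzofuran-3-carbaldehyde F6. Aryllithium 17 adds to both aldehydes much faster than it enolises them, giving the bis-carbinol (2E)-1-[2,4-bis(methoxymethoxy)phenyl]-3-{(2R,3S)-3-{[2,4-bis(methoxymethoxy)phenyl](hydroxy)methyl}-2-[4-(methoxymethoxy)phenyl]-2,3-dihydro-1-benzofuran-5-yl}prop-2-en-1-ol F7 (ring geometry as in 14, carbinol centres as mixtures). Dess–Martin periodinane oxidises both carbinols and returns to 18.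

Further compounds
F1 | step 4 | (3S)-1-bromo-3-(tert-butyldimethylsilyloxy)-3-[4-(methoxymethoxy)phenyl]propan-2-one | CC(C)(C)[Si](C)(C)O[C@@H](c1ccc(OCOC)cc1)C(=O)CBr
F2 | step 4 | (2-fluoro-5-formylphenyl)zinc iodide | O=Cc1ccc(F)c([Zn]I)c1
F3 | step 4 | (1S)-1-(tert-butyldimethylsilyloxy)-3-(2-fluoro-5-formylphenyl)-1-[4-(methoxymethoxy)phenyl]propan-2-one | CC(C)(C)[Si](C)(C)O[C@@H](c1ccc(OCOC)cc1)C(=O)Cc1cc(C=O)ccc1F
F4 | step 6 | (3R)-3-(tert-butyldimethylsilyloxy)-2-(2-fluoro-5-formylphenyl)-3-[4-(methoxymethoxy)phenyl]propanoic acid, both C2 epimers | CC(C)(C)[Si](C)(C)O[C@@H](c1ccc(OCOC)cc1)C(C(=O)O)c1cc(C=O)ccc1F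
F5 | step 6 | (2R,3R)-5-formyl-2-[4-(methoxymethoxy)phenyl]-2,3-dihydro-1-benzofuran-3-carboxylic acid | O=Cc1ccc2c(c1)[C@@H](C(=O)O)[C@H](c1ccc(OCOC)cc1)O2
F6 | step 9 | (2R,3R)-2-[4-(methoxymethoxy)phenyl]-5-[(1E)-3-oxoprop-1-en-1-yl]-2,3-dihydro-1-benzofuran-3-carbaldehyde | O=C/C=C/c1ccc2c(c1)[C@@H](C=O)[C@H](c1ccc(OCOC)cc1)O2
F7 | step 9 | (2E)-1-[2,4-bis(methoxymethoxy)phenyl]-3-{(2R,3S)-3-{[2,4-bis(methoxymethoxy)phenyl](hydroxy)methyl}-2-[4-(methoxymethoxy)phenyl]-2,3-dihydro-1-benzofuran-5-yl}prop-2-en-1-ol, carbinol centres as mixtures | OC(/C=C/c1ccc2c(c1)[C@@H](C(O)c1ccc(OCOC)cc1OCOC)[C@H](c1ccc(OCOC)cc1)O2)c1ccc(OCOC)cc1OCOC
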